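In a one-step world target is made at a steady rate and then ages to over-reaction product, so the make rate cancels from the share of target and the ageing is what we must read.

| flask | starting material | second substrate | coupling partner | free catalyst | remark | time |
|---|---|---|---|---|---|---|
| beta | 0.30 M | 0.30 M | 0.30 M | 7.5 mM | run made earlier |  |
| theta | 0.30 M | 0.30 M | 0.30 M | 3.8 mM | run made earlier |  |
| zeta | 0.30 M | 0.30 M | 0.30 M | 5.6 mM | run made earlier |  |
| alpha | 0.30 M | 0.30 M | 0.45 M | 7.5 mM | run made earlier |  |
| dusk | 0.30 M | 0.300 M | 0.300 M | 7.5 mM | everything together in a closed stirred flask, run for 30 h | 30 h |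
| winter | 0.30 M (fed, over 15.0 h) | 0.300 M | 0.300 M | 7.5 mM | a stirred flask in which starting material is dosed at a steady rate over 15.0 h without added volume, worked up at 30 h | 30 h |
| midnight | 0.30 M | 0.300 M (fed, over 15.0 h) | 0.300 M | 7.5 mM | all but second substrate at the start; second substrate goes in evenly over 15.0 h, the run ends at 30 h | 30 h |
| dawn | 0.30 M | 0.300 M | 0.300 M | 7.5 mM | a single well-mixed tank run continuously and read at steady state, 30 h in it on average |  |

- beta (time / h: target / %, over-reaction product / %): 2.00: 1.5, 0; 6.00: 1.8, 0.6; 10.0: 2.3, 0.5; 15.0: 2.9, 1.3; 25.0: 2.9, 3.7; 30.0: 4.3, 3.6
- theta (time / h: target / %, over-reaction product / %): 6.00: 1.4, 0; 12.0: 2.2, 0.2; 20.0: 2.8, 0.9; 25.0: 2.2, 2.1; 30.0: 2.8, 2.8; 40.0: 1.3, 3.6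
- zeta (time / h: target / %, over-reaction product / %): 3.00: 0.6, 0; 5.00: 2.0, 0; 8.00: 1.6, 0.9; 12.0: 2.3, 0; 20.0: 3.0, 2.1; 40.0: 2.9, 5.0
- alpha (time / h: target / %, over-reaction product / %): 3.00: 1.7, 0; 5.00: 2.5, 1.3; 10.0: 5.0, 2.1; 20.0: 7.1, 5.4; 40.0: 5.9, 11.8

(standard deviation of a reading: 0.5 percentage points)

- the stated concentrations are those of everything mixed, before any reaction; amounts are the same in each set-up
- reactions considered so far: starting material + free catalyst <-> catalyst intermediate A; coupling partner + catalyst intermediate A -> free catalyst + target; second substrate + free catalyst <-> catalyst intermediate B; coupling partner + catalyst intermediate B -> free catalyst + second product; target -> over-reaction product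
- the feed brings no volume worth counting
- the earlier runs were made in a closed, stirred flask

- the set-up with the highest share of target in all that became target or over-reaction product, at the outlet or at the end ("none" if the first two lie within 2 percentage points) (dusk / winter / midnight / dawn / none)
- share of target in all that became target or over-reaction product, at the outlet or at the end, dusk
- share of target in all that became target or over-reaction product, at the outlet or at the end, winter
- share of target in all that became target or over-reaction product, at the outlet or at the end, midnight
- share of target in all that became target or over-reaction product, at the outlet or at the end, dawn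

1. We read the ageing in the alpha run. Over-reaction product stands at 11.8% after 40.0 h, and dividing this by the trapezoid area under the target readings gives 0.0546 h⁻¹. This is our ageing constant, the over-reaction product gained per unit area under the target curve. It is a reading, with a scatter of 0.5 percentage points on each point.

2. The bench rule takes the make as steady, so the share is (1 − exp(−x))/x, with x the ageing constant times the time. For dusk x is 1.64, which gives 49.2%. The tank dawn, with 30 h on average, follows 1/(1 + x) and gives 37.9%. In winter the make rises with c(starting material) during the feed, so target is younger. With 0.819 for the feed, we get 56.9%.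

3. The border is the ratio c(second substrate)/c(free catalyst) in the charge, 40.0. The earlier runs never varied second substrate, so we assume that it holds the catalyst as catalyst intermediate B, the resting state, which makes the target rate inverse first order in c(second substrate). Midnight starts without any, and the feed matches the catalyst charge after 0.375 h. On that assumption the midnight make is far from steady.

4. Integrating that inverse order puts 78.7% of the midnight make inside the feed. Placing this part at the start gives 29.8%, which we expect to be low. We commit to winter as best, above our other figures.

The forecast gave 47% for dusk, 57% for winter, 46% for midnight and 41% for dawn, with winter best, and said of midnight that "formation is earlier"; its midnight figure stands above ours.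

The flasks give 45.1% for dusk, 54.4% for winter, 36.6% for midnight and 38.2% for dawn, and winter is best.

    starting material + free catalyst ⇌ catalyst intermediate A (K = 1.30 M⁻¹, k = 0.00520 M⁻¹ s⁻¹)
    coupling partner + catalyst intermediate A → free catalyst + target (k = 0.00230 M⁻¹ s⁻¹)
    second substrate + free catalyst ⇌ catalyst intermediate B (K = 86.0 M⁻¹, k = 0.00480 M⁻¹ s⁻¹)
    coupling partner + catalyst intermediate B → free catalyst + second product (k = 7.90 × 10⁻⁴ M⁻¹ s⁻¹)
    target → over-reaction product (k = 1.50 × 10⁻⁵ s⁻¹)

In midnight, while second substrate went in, target plus over-reaction product reached 9.30% by 15.0 h, against 4.56% in dusk. From then to 30.0 h, with catalyst intermediate B at 79.4% of the catalyst, target fell to 4.49%, and our constant on the mean target gives a gain of 4.1 points in over-reaction product, where midnight gained 4.1 points. Winter left standing from 30.0 h to 72.0 h takes the same reckoning to 6.1 points, and that flask gained 6.5 points.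

The readings stem from a simulated flask for an exercise; noise was put on by code.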